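Ring C is cut between its two ether oxygens and rebuilt by a Danheiser-type benzannulation. The feature used is its substitution pattern: O–ring B at C1, O–ring D at C4, hydroxyls at C3 and C5, hydrogens at C2 and C6. Heating a racemic 4-aryloxy-3-ethoxycyclobutenone that carries rings D–E with the ethynyl ether of the A–B phenol should form C2–C3 and C1–C6, close ring C at C3–C4 and deliver both hindered diaryl ether oxygens in one operation, with a free C3 phenol and a C5 ethyl ether. Both partners come from diaryl ether phenols made by SNAr or Ullmann coupling and Dakin oxidation; one BBr3 treatment then cleaves eleven methyl ethers and the ethyl ether.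

Key step: step 9

Ring labels: A = terminal 2,4,6-trioxygenated ring, B = its neighbour, C = central ring, D = pentaoxygenated ring, E = terminal 3,4,5-trioxygenated ring. The target has thirteen hydroxyls and four diaryl ether oxygens, so compound 27 carries eleven methyl ethers, one ethyl ether and one free phenol.

Assumption: 2-fluoro-4,6-dimethoxybenzaldehyde (2) is treated as a catalogue compound; otherwise Vilsmeier–Haack formylation of 1-fluoro-3,5-dimethoxybenzene should supply it.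

Step 1
Reactants: 1 2,4,6-trimethoxyphenol; 2 2-fluoro-4,6-dimethoxybenzaldehyde
Product: 3 2-(2,4,6-trimethoxyphenoxy)-4,6-dimethoxybenzaldehyde
Conditions: Cs2CO3, DMF, 110 °C, Ar
Reagents that add atoms: 2-fluoro-4,6-dimethoxybenzaldehyde (2), O=Cc1c(F)cc(OC)cc1OC
Why: Nucleophilic aromatic substitution (SNAr), in which the ortho-formyl group stabilises the anionic adduct and both methoxy groups of 2 lie meta to the fluorine-bearing carbon and so do not deactivate it, should let even the di-ortho-substituted phenoxide of 1 displace fluoride.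

Step 2
Reactants: 3 2-(2,4,6-trimethoxyphenoxy)-4,6-dimethoxybenzaldehyde
Product: 5 2-(2,4,6-trimethoxyphenoxy)-4,6-dimethoxyphenol (A–B phenol), via aryl formate 4 (not isolated)
Conditions: 30% aq. H2O2, H2SO4 (cat.), MeOH, rt
Reagents that add atoms: hydrogen peroxide, OO
Why: Acid-catalysed Dakin oxidation (Baeyer–Villiger-type aryl migration in the hydroperoxide adduct of an aldehyde flanked by ortho and para oxygen donors) should give the formate, which methanol cleaves in the same pot, without a peracid that could attack the electron-rich rings.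

Step 3
Reactants: 5 2-(2,4,6-trimethoxyphenoxy)-4,6-dimethoxyphenol; 6 trichloroethylene
Product: 7 1-[(E)-1,2-dichlorovinyloxy]-4,6-dimethoxy-2-(2,4,6-trimethoxyphenoxy)benzene
Conditions: ClCH=CCl2, K2CO3, DMF, 70 °C
Reagents that add atoms: trichloroethylene (6), ClC=C(Cl)Cl
Why: Base-mediated dehydrochlorination of trichloroethylene to dichloroacetylene and anti addition of the phenoxide (the dichlorovinyl ether entry to ynol ethers) should give the (E)-enol ether, the small linear electrophile tolerating both ortho substituents.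

Step 4
Reactants: 7 1-[(E)-1,2-dichlorovinyloxy]-4,6-dimethoxy-2-(2,4,6-trimethoxyphenoxy)benzene
Product: 10 1-(ethynyloxy)-4,6-dimethoxy-2-(2,4,6-trimethoxyphenoxy)benzene (A–B ethynyl ether), via chloroethynyl ether 8 (not isolated), via lithium aryloxyacetylide 9 (not isolated)
Conditions: n-BuLi (2.2 equiv), THF, −78 °C; sat. aq. NH4Cl, −78 → 0 °C; short basic alumina plug, kept cold as a toluene solution and used the same day
Reagents that add atoms: none
Why: Dehydrochlorination to the chloroalkyne followed by chlorine–lithium exchange should give the lithium acetylide, which is protonated cold, and at −78 °C ring lithiation of the methoxyarenes should not compete.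

Step 5
Reactants: 11 3,4,5-trimethoxyphenol; 12 2-bromo-3,4,5-trimethoxybenzaldehyde
Product: 13 3,4,5-trimethoxy-2-(3,4,5-trimethoxyphenoxy)benzaldehyde
Conditions: CuI (10 mol%), N,N-dimethylglycine·HCl (30 mol%), Cs2CO3, 1,4-dioxane, 100 °C
Reagents that add atoms: 2-bromo-3,4,5-trimethoxybenzaldehyde (12), COc1cc(C=O)c(Br)c(OC)c1OC
Why: Ullmann-type copper-catalysed C–O coupling should work because the ortho-formyl group activates the bromide and the phenol 11 has no ortho substituent.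

Step 6
Reactants: 13 3,4,5-trimethoxy-2-(3,4,5-trimethoxyphenoxy)benzaldehyde
Product: 15 3,4,5-trimethoxy-2-(3,4,5-trimethoxyphenoxy)phenol (D–E phenol), via aryl formate 14 (not isolated)
Conditions: 30% aq. H2O2, H2SO4 (cat.), MeOH, rt
Reagents that add atoms: hydrogen peroxide, OO
Why: Acid-catalysed Dakin oxidation as in step 2, the migrating ring carrying an ortho aryloxy and a para methoxy donor.

Step 7
Reactants: 15 3,4,5-trimethoxy-2-(3,4,5-trimethoxyphenoxy)phenol; 16 ethyl bromoacetate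
Product: 18 2-[3,4,5-trimethoxy-2-(3,4,5-trimethoxyphenoxy)phenoxy]acetic acid, via ethyl ester 17 (not isolated)
Conditions: BrCH2CO2Et, K2CO3, DMF, rt; then LiOH·H2O, THF/H2O, rt; 1 M HCl
Reagents that add atoms: ethyl bromoacetate (16), CCOC(=O)CBr; lithium hydroxide LiOH, [Li+].[OH-]
Why: Williamson ether synthesis on a phenoxide with only one ortho substituent, followed by saponification of the ethyl ester in the same pot.

Step 8
Reactants: 18 2-[3,4,5-trimethoxy-2-(3,4,5-trimethoxyphenoxy)phenoxy]acetic acid; 19 ethoxyacetylene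
Product: 22 racemic 3-ethoxy-4-[3,4,5-trimethoxy-2-(3,4,5-trimethoxyphenoxy)phenoxy]cyclobut-2-en-1-one, via acid chloride 20 (not isolated), via aryloxyketene 21 (not isolated)
Conditions: Me2C=C(Cl)NMe2 (1.1 equiv), CH2Cl2, 0 °C → rt; then slow addition to HC≡COEt (4 equiv), Et3N (1.3 equiv), CH2Cl2, 0 °C → rt
Reagents that add atoms: ethoxyacetylene (19), CCOC#C
Why: The chloroenamine makes the acid chloride under neutral conditions that spare the electron-rich rings, triethylamine dehydrochlorinates it to the aryloxyketene, and a ketene–ynol ether [2+2] cycloaddition, in which the terminal alkyne carbon bonds to the ketene carbonyl carbon, should give the cyclobutenone as a racemate whose C4 centre is erased in step 9.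

Step 9
Reactants: 22 racemic 3-ethoxy-4-[3,4,5-trimethoxy-2-(3,4,5-trimethoxyphenoxy)phenoxy]cyclobut-2-en-1-one; 10 1-(ethynyloxy)-4,6-dimethoxy-2-(2,4,6-trimethoxyphenoxy)benzene
Product: 27 3-ethoxy-5-[4,6-dimethoxy-2-(2,4,6-trimethoxyphenoxy)phenoxy]-2-[3,4,5-trimethoxy-2-(3,4,5-trimethoxyphenoxy)phenoxy]phenol, via vinylketene 23 (not isolated), via 4-vinylcyclobutenone 24 (not isolated), via dienylketene 25 (not isolated), via cyclohexadienone 26 (not isolated)
Conditions: 10 (1.5 equiv), PhMe (0.2 M), 80 → 110 °C, Ar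
Reagents that add atoms: 1-(ethynyloxy)-4,6-dimethoxy-2-(2,4,6-trimethoxyphenoxy)benzene (10), COc1cc(OC)c(Oc2cc(OC)cc(OC)c2OC#C)c(OC)c1
Why: Proposed new method: thermal 4π opening of 22, with the C4 aryloxy group expected to rotate outward, gives vinylketene 23, whose ketene C=C adds [2+2] to ynol ether 10 to give 24, and a second 4π opening gives dienylketene 25, which closes to dienone 26 and tautomerises to phenol 27. The closest known reaction type is the Danheiser benzannulation of cyclobutenones with alkoxy- and silyloxyacetylenes; what has not been shown is an aryloxyacetylene paired with a 4-aryloxy-3-alkoxycyclobutenone. Ring C closes by a thermal disrotatory 6π electrocyclisation that re-forms C3–C4, after the cycloaddition has made C2–C3 and C1–C6. No stereocentre is set, since the sp3 centres of 22, 24 and 26 disappear on aromatisation. The step needs regioselectivity in the [2+2] addition, which the polarised ynol ether should secure: its terminal carbon is the nucleophile and bonds to the ketene carbonyl carbon, so the ring B oxygen ends meta to the new hydroxyl and para to the ring D oxygen. The two ortho substituents on ring B twist the aryl group away from the oxygen lone pair and keep the alkyne electron-rich, the missing β-hydrogen excludes retro-ene loss of the ynol ether, and its excess limits acylation of 27 by the ketene.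

Step 10
Reactants: 27 3-ethoxy-5-[4,6-dimethoxy-2-(2,4,6-trimethoxyphenoxy)phenoxy]-2-[3,4,5-trimethoxy-2-(3,4,5-trimethoxyphenoxy)phenoxy]phenol
Product: 28 2-[3,4,5-trihydroxy-2-(3,4,5-trihydroxyphenoxy)phenoxy]-5-[4,6-dihydroxy-2-(2,4,6-trihydroxyphenoxy)phenoxy]benzene-1,3-diol (CNP0243665.0)
Conditions: BBr3 (30 equiv), CH2Cl2, −78 °C → rt; H2O, 0 °C; Sephadex LH-20, degassed MeOH, Ar
Reagents that add atoms: none
Why: Lewis-acid-mediated cleavage of aryl alkyl ethers (BBr3 dealkylation) should remove all eleven methyl groups and the ethyl group, while the four diaryl ether bonds, which cannot give an alkyl bromide, stay intact.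

Compound list

1 | 2,4,6-trimethoxyphenol | COc1cc(OC)c(O)c(OC)c1 | starting material
2 | 2-fluoro-4,6-dimethoxybenzaldehyde | O=Cc1c(F)cc(OC)cc1OC | starting material
3 | 2-(2,4,6-trimethoxyphenoxy)-4,6-dimethoxybenzaldehyde | COc1cc(OC)c(Oc2cc(OC)cc(OC)c2C=O)c(OC)c1 | intermediate
4 | 2-(2,4,6-trimethoxyphenoxy)-4,6-dimethoxyphenyl formate (not isolated) | COc1cc(OC)c(Oc2cc(OC)cc(OC)c2OC=O)c(OC)c1 | intermediate
5 | 2-(2,4,6-trimethoxyphenoxy)-4,6-dimethoxyphenol (A–B phenol) | COc1cc(OC)c(Oc2cc(OC)cc(OC)c2O)c(OC)c1 | intermediate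
6 | trichloroethylene | ClC=C(Cl)Cl | starting material
7 | 1-[(E)-1,2-dichlorovinyloxy]-4,6-dimethoxy-2-(2,4,6-trimethoxyphenoxy)benzene | COc1cc(OC)c(Oc2cc(OC)cc(OC)c2O/C(Cl)=C\Cl)c(OC)c1 | intermediate
8 | 1-(chloroethynyloxy)-4,6-dimethoxy-2-(2,4,6-trimethoxyphenoxy)benzene (not isolated) | COc1cc(OC)c(Oc2cc(OC)cc(OC)c2OC#CCl)c(OC)c1 | intermediate
9 | lithium 2-[4,6-dimethoxy-2-(2,4,6-trimethoxyphenoxy)phenoxy]acetylide (not isolated) | COc1cc(OC)c(Oc2cc(OC)cc(OC)c2OC#C[Li])c(OC)c1 | intermediate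
10 | 1-(ethynyloxy)-4,6-dimethoxy-2-(2,4,6-trimethoxyphenoxy)benzene (A–B ethynyl ether) | COc1cc(OC)c(Oc2cc(OC)cc(OC)c2OC#C)c(OC)c1 | intermediate
11 | 3,4,5-trimethoxyphenol | COc1cc(O)cc(OC)c1OC | starting material
12 | 2-bromo-3,4,5-trimethoxybenzaldehyde | COc1cc(C=O)c(Br)c(OC)c1OC | starting material
13 | 3,4,5-trimethoxy-2-(3,4,5-trimethoxyphenoxy)benzaldehyde | COc1cc(C=O)c(Oc2cc(OC)c(OC)c(OC)c2)c(OC)c1OC | intermediate
14 | 3,4,5-trimethoxy-2-(3,4,5-trimethoxyphenoxy)phenyl formate (not isolated) | COc1cc(OC=O)c(Oc2cc(OC)c(OC)c(OC)c2)c(OC)c1OC | intermediate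
15 | 3,4,5-trimethoxy-2-(3,4,5-trimethoxyphenoxy)phenol (D–E phenol) | COc1cc(O)c(Oc2cc(OC)c(OC)c(OC)c2)c(OC)c1OC | intermediate
16 | ethyl bromoacetate | CCOC(=O)CBr | starting material
17 | ethyl 2-[3,4,5-trimethoxy-2-(3,4,5-trimethoxyphenoxy)phenoxy]acetate (not isolated) | CCOC(=O)COc1cc(OC)c(OC)c(OC)c1Oc1cc(OC)c(OC)c(OC)c1 | intermediate
18 | 2-[3,4,5-trimethoxy-2-(3,4,5-trimethoxyphenoxy)phenoxy]acetic acid | OC(=O)COc1cc(OC)c(OC)c(OC)c1Oc1cc(OC)c(OC)c(OC)c1 | intermediate
19 | ethoxyacetylene | CCOC#C | starting material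
20 | 2-[3,4,5-trimethoxy-2-(3,4,5-trimethoxyphenoxy)phenoxy]acetyl chloride (not isolated) | ClC(=O)COc1cc(OC)c(OC)c(OC)c1Oc1cc(OC)c(OC)c(OC)c1 | intermediate
21 | 2-[3,4,5-trimethoxy-2-(3,4,5-trimethoxyphenoxy)phenoxy]ethen-1-one, the aryloxyketene (not isolated) | O=C=COc1cc(OC)c(OC)c(OC)c1Oc1cc(OC)c(OC)c(OC)c1 | intermediate
22 | racemic 3-ethoxy-4-[3,4,5-trimethoxy-2-(3,4,5-trimethoxyphenoxy)phenoxy]cyclobut-2-en-1-one | O=C1C=C(OCC)C1Oc1cc(OC)c(OC)c(OC)c1Oc1cc(OC)c(OC)c(OC)c1 | intermediate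
23 | (3Z)-3-ethoxy-4-[3,4,5-trimethoxy-2-(3,4,5-trimethoxyphenoxy)phenoxy]buta-1,3-dien-1-one, the vinylketene, geometry as expected from outward rotation (not isolated) | O=C=C/C(OCC)=C/Oc1cc(OC)c(OC)c(OC)c1Oc1cc(OC)c(OC)c(OC)c1 | intermediate
24 | racemic 3-[4,6-dimethoxy-2-(2,4,6-trimethoxyphenoxy)phenoxy]-4-{(Z)-1-ethoxy-2-[3,4,5-trimethoxy-2-(3,4,5-trimethoxyphenoxy)phenoxy]vinyl}cyclobut-2-en-1-one (not isolated) | O=C1C=C(Oc2c(OC)cc(OC)cc2Oc2c(OC)cc(OC)cc2OC)C1/C(OCC)=C/Oc1cc(OC)c(OC)c(OC)c1Oc1cc(OC)c(OC)c(OC)c1 | intermediate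
25 | (3E,5Z)-3-[4,6-dimethoxy-2-(2,4,6-trimethoxyphenoxy)phenoxy]-5-ethoxy-6-[3,4,5-trimethoxy-2-(3,4,5-trimethoxyphenoxy)phenoxy]hexa-1,3,5-trien-1-one, the dienylketene (not isolated) | O=C=C/C(Oc1c(OC)cc(OC)cc1Oc1c(OC)cc(OC)cc1OC)=C\C(OCC)=C\Oc1cc(OC)c(OC)c(OC)c1Oc1cc(OC)c(OC)c(OC)c1 | intermediate
26 | racemic 3-[4,6-dimethoxy-2-(2,4,6-trimethoxyphenoxy)phenoxy]-5-ethoxy-6-[3,4,5-trimethoxy-2-(3,4,5-trimethoxyphenoxy)phenoxy]cyclohexa-2,4-dien-1-one (not isolated) | O=C1C=C(Oc2c(OC)cc(OC)cc2Oc2c(OC)cc(OC)cc2OC)C=C(OCC)C1Oc1cc(OC)c(OC)c(OC)c1Oc1cc(OC)c(OC)c(OC)c1 | intermediate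
27 | 3-ethoxy-5-[4,6-dimethoxy-2-(2,4,6-trimethoxyphenoxy)phenoxy]-2-[3,4,5-trimethoxy-2-(3,4,5-trimethoxyphenoxy)phenoxy]phenol | COc1cc(OC)c(Oc2cc(OC)cc(OC)c2Oc2cc(O)c(Oc3cc(OC)c(OC)c(OC)c3Oc3cc(OC)c(OC)c(OC)c3)c(OCC)c2)c(OC)c1 | intermediate
28 | 2-[3,4,5-trihydroxy-2-(3,4,5-trihydroxyphenoxy)phenoxy]-5-[4,6-dihydroxy-2-(2,4,6-trihydroxyphenoxy)phenoxy]benzene-1,3-diol (CNP0243665.0, no stereocentre) | Oc1cc(O)c(Oc2cc(O)cc(O)c2Oc2cc(O)c(Oc3cc(O)c(O)c(O)c3Oc3cc(O)c(O)c(O)c3)c(O)c2)c(O)c1 | target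

Total step count: 10. Longest linear sequence: 6 steps (1, 2, 3, 4, 9, 10 or 5, 6, 7, 8, 9, 10).

Steps most likely to fail

Step 9 (Proposed new method). The vinylketene may dimerise or acylate the product phenol faster than the hindered aryl ynol ether intercepts it, or the ynol ether may polymerise on heating. The fallback uses known Ullmann-type chemistry, sets out from 5 and returns to the route at 28. 4-Bromo-2,6-dimethoxyphenol is benzylated (BnBr, K2CO3, DMF) to 2-(benzyloxy)-5-bromo-1,3-dimethoxybenzene F1. Its unhindered bromide is coupled with the hindered phenol 5 (CuI, picolinic acid, K3PO4, DMSO, 90 °C) to give the A–B–C benzyl ether F2, and hydrogenolysis (H2, Pd/C, EtOAc) frees the ring C phenol F3. Rieche formylation of 5-bromo-1,2,3-trimethoxybenzene (Cl2CHOMe, TiCl4, CH2Cl2), whose two free positions are equivalent, gives 6-bromo-2,3,4-trimethoxybenzaldehyde F4. Its formyl-activated bromide is coupled with F3 (CuI, N,N-dimethylglycine·HCl, Cs2CO3, dioxane, 100 °C) to give the A–B–C–D aldehyde F5. Dakin oxidation as in step 2 leads through the aryl formate F6 to the ring D phenol F7, which is arylated with 5-bromo-1,2,3-trimethoxybenzene (CuI, picolinic acid, K3PO4, DMSO, 100 °C) to the tridecamethyl ether F8. BBr3 as in step 10 then gives 28.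

Step 4. The terminal ynol ether may polymerise or hydrate during work-up and concentration. The fallback sets out from 7 and returns at 10. The lithium acetylide 9 is silylated and not protonated (n-BuLi, THF, −78 °C; TMSCl) to give the trimethylsilylethynyl ether F9, which can be chromatographed and stored. K2CO3 in MeOH at 0 °C releases 10 just before step 9, and it is carried forward as a toluene solution.

Step 10. Ether cleavage may stop short at some of the twelve sites, and the air-sensitive polyphenol may be lost by oxidation during purification. The fallback sets out from 27 and returns at 28. The crude BBr3 product is acetylated (Ac2O, pyridine, DMAP cat.) to the tridecaacetate F10, which is purified on silica away from partly alkylated material. Deacetylation under non-oxidising conditions (HCl from AcCl in degassed MeOH, rt, Ar) should then give 28.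

Further compounds

F1 | step 9 | 2-(benzyloxy)-5-bromo-1,3-dimethoxybenzene | COc1cc(Br)cc(OC)c1OCc1ccccc1
F2 | step 9 | 2-(benzyloxy)-5-[4,6-dimethoxy-2-(2,4,6-trimethoxyphenoxy)phenoxy]-1,3-dimethoxybenzene | COc1cc(OC)c(Oc2cc(OC)cc(OC)c2Oc2cc(OC)c(OCc3ccccc3)c(OC)c2)c(OC)c1
F3 | step 9 | 4-[4,6-dimethoxy-2-(2,4,6-trimethoxyphenoxy)phenoxy]-2,6-dimethoxyphenol | COc1cc(OC)c(Oc2cc(OC)cc(OC)c2Oc2cc(OC)c(O)c(OC)c2)c(OC)c1
F4 | step 9 | 6-bromo-2,3,4-trimethoxybenzaldehyde | COc1cc(Br)c(C=O)c(OC)c1OC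
F5 | step 9 | 6-{4-[4,6-dimethoxy-2-(2,4,6-trimethoxyphenoxy)phenoxy]-2,6-dimethoxyphenoxy}-2,3,4-trimethoxybenzaldehyde | COc1cc(OC)c(Oc2cc(OC)cc(OC)c2Oc2cc(OC)c(Oc3cc(OC)c(OC)c(OC)c3C=O)c(OC)c2)c(OC)c1
F6 | step 9 | 6-{4-[4,6-dimethoxy-2-(2,4,6-trimethoxyphenoxy)phenoxy]-2,6-dimethoxyphenoxy}-2,3,4-trimethoxyphenyl formate | COc1cc(OC)c(Oc2cc(OC)cc(OC)c2Oc2cc(OC)c(Oc3cc(OC)c(OC)c(OC)c3OC=O)c(OC)c2)c(OC)c1
F7 | step 9 | 6-{4-[4,6-dimethoxy-2-(2,4,6-trimethoxyphenoxy)phenoxy]-2,6-dimethoxyphenoxy}-2,3,4-trimethoxyphenol | COc1cc(OC)c(Oc2cc(OC)cc(OC)c2Oc2cc(OC)c(Oc3cc(OC)c(OC)c(OC)c3O)c(OC)c2)c(OC)c1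
F8 | step 9 | tridecamethyl ether of the target | COc1cc(OC)c(Oc2cc(OC)cc(OC)c2Oc2cc(OC)c(Oc3cc(OC)c(OC)c(OC)c3Oc3cc(OC)c(OC)c(OC)c3)c(OC)c2)c(OC)c1
F9 | step 4 | {2-[4,6-dimethoxy-2-(2,4,6-trimethoxyphenoxy)phenoxy]ethynyl}trimethylsilane | COc1cc(OC)c(Oc2cc(OC)cc(OC)c2OC#C[Si](C)(C)C)c(OC)c1
F10 | step 10 | tridecaacetate of the target | CC(=O)Oc1cc(OC(C)=O)c(Oc2cc(OC(C)=O)cc(OC(C)=O)c2Oc2cc(OC(C)=O)c(Oc3cc(OC(C)=O)c(OC(C)=O)c(OC(C)=O)c3Oc3cc(OC(C)=O)c(OC(C)=O)c(OC(C)=O)c3)c(OC(C)=O)c2)c(OC(C)=O)c1
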